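The numbers in the tables are calculated for an exercise.

**Two walls.** In maple, Qb cannot stay at its charge of 25.0 mM while Qa is being diverted, and it cannot fall below 9.00 mM, the charge less two Qb for each Qa. In the proposed scheme, Qa either turns into Qc by itself or takes one Qb to give Qe, and Qe takes a second Qb to give Qf. Crystals of Qd count as Qc.

| setting | noon | dusk | winter | autumn | ash | maple |
|---|---|---|---|---|---|---|
| Qa | 0.0056 M | 0.0060 M | 0.0094 M | 0.0050 M | 0.0050 M | 0.0080 M |
| Qb | 6 mM | 6 mM | 6 mM | 16 mM | 6.00 mM | 25.0 mM |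
| remark | run made earlier | run made earlier | run made earlier | run made earlier |  |  |
| time |  |  |  |  | 15 min | 15 min |

- noon (time / min: Qc / %, Qa / %): 4.00: 44.8, 14.0; 8.00: 53.0, 3.8; 12.0: 55.6, 2.5; 15.0: 55.4, 1.2
- dusk (time / min: Qc / %, Qa / %): 4.00: 45.4, 17.0; 8.00: 53.4, 4.0; 12.0: 56.9, 1.5; 15.0: 55.5, 0
- winter (time / min: Qc / %, Qa / %): 4.00: 46.7, 17.5; 8.00: 57.4, 4.1; 12.0: 58.3, 3.1; 15.0: 60.3, 0.9
- autumn (time / min: Qc / %, Qa / %): 4.00: 27.6, 6.0; 8.00: 24.7, 0.2; 12.0: 28.1, 0.2; 15.0: 26.8, 0.4

(readings scatter by 1 percentage point)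

- for Qc the Qd is counted in
- as a solid, counted per litre of solution: Qd
- what may be going on: Qb + Qe -> Qf; Qa + Qb -> Qe; Qa -> Qc; Qd <-> Qc

* the flask that ends with the higher amount of Qc, in percent of the Qa charged, or "neither" when 2 percentage points or less lies between them (ash / maple / neither)
* final Qc, as a percentage of the Qa charged, in ash
* final Qc, as a percentage of the Qa charged, in maple

**Break-even level.** If the first route runs with Qa and the second with Qa times Qb, the share of Qa reaching Qc at any moment is K/(K+[Qb]). The autumn readings average 26.8% Qc, so at two Qb per diverted Qa its Qb falls from 16 mM to about 8.68 mM, a mean of 12.3 mM. As a reading, that gives K = 4.52 mM, the break-even level: the Qb concentration at which Qa goes equally to Qc and to Qe, a selectivity factor in concentration units.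

**My bracket.** Maple's two walls give a floor of 15.3% and a ceiling of 33.4%. Ash's floor, with Qb at its charge, is 43.0%, which clears maple's ceiling by 9.6 percentage points. Taking Qb at the mean of its charge and its remainder, with two Qb per Qa diverted at the floor share, gives maple an estimate of 19.9%. In ash the same step gives 58.9%, and repeating it gives 53.4%.

**The forecast.** It names ash, with 54% in ash and 19.5% in maple, holding that the selectivity for Qc “improves as Qb is used up”. Ash's figure lies between my two, and maple's lies just under my 19.9%.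

**The result.** Ash ends at 54.0% and maple at 20.3%, so ash holds more.

    Qb + Qe → Qf (k = 0.810 L mol⁻¹ s⁻¹)
    Qa + Qb → Qe (k = 0.850 L mol⁻¹ s⁻¹)
    Qa → Qc (k = 0.00430 s⁻¹)
    Qd ⇌ Qc, rate k4*(cs4 - [Qc]) while solid is left; crystals form when [Qc] > cs4 (solubility = 0.480 mM, k = 1.10 s⁻¹)

Maple keeps 49.0% of its Qb at 15.0 min, and K with the mean of charge and remainder gives 19.5%. A neighbour of maple charged with 0.062 M of Qb keeps 76% of it, so K gives 7.65%, and that flask ends at 8.24%.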